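In the winter run a fast start followed by a slow straight line invites the reading of one stoichiometric turnover of the catalyst, but the same curve appears if added ligand takes free catalyst out of work within the first days.

- winter: substrate 20 mM; reagent 40 mM; free catalyst 3 mM; second catalyst 0.21 mM; added ligand 13 mM; run made earlier
- flask: substrate 20 mM; reagent 40.0 mM; free catalyst 3.0 mM; second catalyst 0.42 mM; added ligand 13 mM

winter run (percent of the substrate charged)

| time / d | product / % |
|---|---|
| 0.500 | 5.6 |
| 1.04 | 9.5 |
| 2.50 | 12.2 |
| 6.00 | 18.1 |

(standard deviation of a reading: 0.5 percentage points)

- no earlier run changes the charge of free catalyst; that part of a forecast is a guess
- "the catalyst" is free catalyst with its forms; second catalyst is a second catalyst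
- what has left substrate counts as converted, also if it is not yet product
- no earlier run changes the charge of second catalyst; that part of a forecast is a guess
- no earlier run changes the charge of reagent; that part of a forecast is a guess

* apparent order in free catalyst when 30 % of the substrate are converted (percent change of the rate of making product for one percent more free catalyst charged)
* apparent order in reagent when 30 % of the substrate are converted (percent change of the rate of making product for one percent more reagent charged)
* factor on the rate of making product when 30 % of the substrate are converted if reagent is charged twice over

Dividing the winter run's late slope by its slope over the first reading makes time drop out and leaves a reading of 0.151, but that first slope already averages over the fall in activity, so the share still working may lie well below this ratio. I therefore assume that free catalyst is small beside a form bound one to one to added ligand, in balance with it. Free catalyst then goes as catalyst charged over ligand left, and extra catalyst both adds to the top and uses up ligand. So I carry the ligand load λ, the catalyst charged over the ligand left once each catalyst has taken one 0.300, and the order in free catalyst in the new flask is 1 + λ, which is 1.30. Reagent was never varied, so I guess that it enters after the step that paces the line, with order about 0 and doubling factor about 1.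

The forecast gives 0.8, 0.5 and 1.4, on the ground that “Rate should then scale roughly with total catalyst”.

The flask gives 1.3, −7.8 × 10⁻⁴ and 0.999.

    substrate + free catalyst → free catalyst + intermediate (k = 7.76 M⁻¹ h⁻¹)
    reagent + second catalyst + intermediate → second catalyst + product (k = 14600 M⁻² h⁻¹)
    free catalyst + added ligand ⇌ idle complex (K = 2720 M⁻¹, k = 20.9 M⁻¹ h⁻¹)

After 15.0 d this flask holds 96.5 % of the catalyst as idle complex, an off-cycle form, and 77.7 % of the added ligand stays free, so bound over free ligand stands at 0.286 against λ of 0.300. The order exceeds the plain catalytic one because of this binding: the same flask run without the path to idle complex has order 0.95, not 1.3, a difference of 0.332 against λ of 0.300.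

The earlier runs and the new flask are simulated for an exercise.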